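All runs were generated by integration for an exercise.

I decide to rank these flasks by counting turnovers: how many each catalyst must make, and how many the time allows.

| flask | substrate | partner | free catalyst | added ligand | temperature | remark | time |
|---|---|---|---|---|---|---|---|
| autumn | 0.0084 M | 0.0726 M | 5.5 mM | 16 mM | −18 °C | run made earlier |  |
| winter | 0.041 M | 0.0726 M | 5.5 mM | 16 mM | 10 °C | run made earlier |  |
| summer | 0.066 M | 0.0726 M | 2.7 mM | 16 mM | −18 °C | run made earlier |  |
| green | 0.015 M | 0.0726 M | 5.5 mM | 25 mM | −30 °C |  | 30 min |
| ochre | 0.066 M | 0.300 M | 5.5 mM | 16 mM | 20 °C |  | 30 min |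
| amber | 0.066 M | 0.0726 M | 5.5 mM | 16 mM | 0 °C |  | 30 min |
| red | 0.040 M | 0.0726 M | 2.0 mM | 16 mM | 0 °C |  | 30 min |

- autumn (time / min: product / %): 15.0: 3.5; 30.0: 18.9; 50.0: 43.9; 60.0: 56.8; 80.0: 80.5
- winter (time / min: product / %): 1.50: 8.1; 5.00: 38.1; 10.0: 75.9; 12.0: 88.9; 20.0: 99.5
- summer (time / min: product / %): 6.00: 0.1; 12.0: 0.3; 20.0: 0.8; 40.0: 2.5; 80.0: 5.7

(standard deviation of a reading: 0.5 percentage points)

* the flasks by amount of product, in percent of the substrate charged, highest first, at 30 min (green / ochre / amber / red)
* the amount of product, in percent of the substrate charged of the flask you put first, at 30 min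
* the amount of product, in percent of the substrate charged of the flask you put last, at 30 min

- a reading or a percentage of product counts all its forms, free or not
- no earlier run changes the charge of added ligand; that part of a forecast is a guess

The substrate charged over the catalyst charged gives the turnovers needed, 12.0 in ochre and amber, 20.0 in red and 2.73 in green. The supply comes from the steady slope per catalyst, the turnover frequency, as read from the runs:

autumn, −18 °C: 0.0193 min⁻¹

summer, −18 °C: 0.0196 min⁻¹

winter, 10 °C: 0.564 min⁻¹

Autumn and summer agree, although their charges of substrate and catalyst differ, so I count per catalyst. Now I take two extreme flasks, each turning steadily for 30 min: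

cold flask, at autumn's frequency: 0.579 turnovers

hot flask, at winter's frequency: 16.9 turnovers

Ochre, at 20 °C with 0.300 M of partner, should stand above the hot flask, whose supply exceeds ochre's need, so I expect it to finish. The margin is a factor 1.41 before any lag. Amber and red, both at 0 °C, lie between the extremes, and at one frequency red's share is 0.600 of amber's. Green runs colder than autumn. Taking autumn's count at 30 min, 0.289 turnovers, as a rough ceiling, I estimate green below 10.6%, guessing that its extra ligand does not speed it.

The forecast says ochre > amber > red > green, with top 99.3% and low 0.5%, on the ground “zero order in substrate and first order in catalyst”. Its low lies under my ceiling.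

The flasks give ochre > amber > red > green: ochre 100%, amber 46.0%, red 28.8%, green 0.0437%.

    catalyst intermediate E → free catalyst + product (k = 0.104 s⁻¹, Ea = 78.0 kJ mol⁻¹)
    crystals ⇌ product, rate k2*(cs2 - [product]) while solid is left; crystals form when [product] > cs2 (solubility = 12.0 mM, k = 0.0185 s⁻¹)
    catalyst intermediate A → catalyst intermediate B (k = 0.0121 s⁻¹, Ea = 82.0 kJ mol⁻¹)
    catalyst intermediate C → released group + catalyst intermediate D (k = 0.0946 s⁻¹, Ea = 64.0 kJ mol⁻¹)
    partner + free catalyst → catalyst intermediate A (k = 0.918 M⁻¹ s⁻¹, Ea = 53.0 kJ mol⁻¹)
    free catalyst + added ligand ⇌ idle complex, settled at all times (K = 260 M⁻¹, ΔH = −13.0 kJ mol⁻¹)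
    substrate + catalyst intermediate B → catalyst intermediate C (k = 22.1 M⁻¹ s⁻¹, Ea = 39.0 kJ mol⁻¹)
    catalyst intermediate D → catalyst intermediate E (k = 0.00925 s⁻¹, Ea = 76.0 kJ mol⁻¹)
    (constants at 0 °C)

In ochre, the step from catalyst intermediate D to catalyst intermediate E, passed once per turnover, has half of its turnover up to 30 min behind it at 2.49 min, so 6.00 of the 12.0 turnovers have passed that step far sooner than the 30 min allowed. The neighbour, ochre repeated at −5 °C, needs the same 12.0 turnovers but makes 3.84 of them in 30 min, inside the span from 0.579 to 16.9, and stands at 32.0% of the substrate charged.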